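**Slow opening.** In Monday's flask the starting material opens to intermediate and leaving ligand with a half-life of 12 h, forward step alone, against a run of 12 h. Anything faster has that long to eat starting material. The five flasks differ in their charge of protic impurity.

common to all: starting material 0.071 M; coupling partner 0.213 M (fed, over 12 h); time 12 h

| charge | protic impurity | remark |
|---|---|---|
| Monday's | 0.00500 M | the fed solution adds 0.25 times the starting volume |
| Wednesday's | 0.0100 M | the fed solution adds 0.25 times the starting volume |
| Tuesday's | 0.0200 M | the fed solution adds 0.25 times the starting volume |
| Saturday's | 0.0400 M | the fed solution adds 0.25 times the starting volume |
| Sunday's | 0.0800 M | the fed solution adds 0.25 times the starting volume |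

    starting material → decomposition product (k1 = 1.7 × 10⁻⁴ /h)
    starting material + protic impurity → quenched substrate (k2 = 100 /M/h)
    starting material ⇌ intermediate + leaving ligand (K3 = 1.8 × 10⁻⁶ M, k3 = 0.057 /h)
    coupling partner + intermediate → target (k4 = 2500 /M/h)
    intermediate → side product (k5 = 0.029 /h)

- amount of target at the end, in percent of the starting material charged for Monday's, Wednesday's, Tuesday's, Saturday's, Sunday's, in this order
- the shape of the row from first to last (falls all the way / rises all the way / hardly changes / falls, then rises / rises, then falls)

- amounts are per litre of the starting volume; all of the dose is in the solution fed
- "hardly changes" means that all values lie within two and a half points (for a concentration: within two and a half percent of the largest)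
- run time (Monday's): 12 h

**First entry.** Starting material is the limiting reagent, with coupling partner charged at 3.00 times its amount. In Monday's flask the protic impurity, facing starting material at its charge, has a half-life of 0.0976 h, far shorter than the opening. So each mole of impurity takes one mole of starting material at the outset. That writes off 7.04% of Monday's charge, and this figure is the quantity to carry: the impurity share, protic impurity charged over starting material charged.

**Small entries.** Reckoned with starting material held at its full charge for the whole run, decomposition product comes to 0.204% of Monday's charge, an upper bound, since starting material falls. Side product is minor too: the intermediate's half-life towards it is 24 h, while capture by a tenth of the coupling partner has a half-life of 0.781 min.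

**Closing entries.** Monday's flask keeps 93.0% of its charge after the quench, and the forward opening passes 49.5% of that in the run. The ceiling for target is therefore 46.1%. But that ceiling counts each opening as final. Leaving ligand retakes intermediate with a constant 12.7 times that of the coupling partner, so this reckoning puts Monday's target below the ceiling, by an amount it does not fix. The share climbs along the row to 113% on Sunday's flask, above the whole charge, so the reckoning has the row falling from first to last.

**The result.** The forecast gave 24.7%, 23.4%, 20.7%, 14.6% and 1.2%, shape falls all the way, holding that “the released ligand competes with the coupling partner for the intermediate”. The flasks give 24.7%, 23.4%, 20.7%, 14.5% and 1.01%, shape falls all the way, with Monday's target under its ceiling of 46.1%.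

**Row's cause.** The quench is the largest single effect behind the fall from Monday's flask to Sunday's: that change is −24 percentage points, and with the quench removed it is 0 points. The share reads the same books, since Monday's 7.04% stands as 7.04% quenched substrate and Saturday's 56.3% as 56.3%. In Sunday's flask, with a share of 113%, quenched substrate reaches 99.0%, starting material stands at 0%, and target ends at 1.01%.

The rate constants were chosen freely; the run is a simulation.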